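A direct plan would couple the MOM-protected 5-bromodihydrocapsaicin A1 with the MOM-protected 5-borylvanillin pinacol ester A2 by Suzuki reaction to the biaryl aldehyde A3, would turn the formyl group into the pent-4-enamide arm of the biaryl bis-amide A4, and would complete the alkene by B-alkyl Suzuki coupling with (E)-1-bromo-3-methylbut-1-ene A5 before deprotection.
Its weakest steps would be:
- the protection, borylation and deprotection around the coupling of A1 with A2, which would add length without complexity;
- the oxime reduction and acylation leading from A3 to A4, which would rebuild an arm that a natural monomer already holds;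
- the late hydroboration–coupling of A4 with A5, in which amide N–H bonds would consume borane and β-hydride elimination would compete.

The route rests on the C5–C5' biaryl bond alone and exploits the phenol oxygen O4 that sits beside C5 on each ring, with C3 blocked by OMe. 5-Bromodihydrocapsaicin (ring B) and capsaicin (ring A) are tied O4-to-O4' by a di-tert-butylsilylene bridge, and a palladium-catalysed intramolecular C–H arylation closes a seven-membered dioxasilepine ring, in which C5'–Br can reach only C5–H. One operation thus forms the biphenol bond with complete cross-selectivity, as a controlled copy of the presumed phenol dimerization. No boron partner is needed, the bridge is the only protecting group, and both amide arms, the E-alkene included, arrive intact from the natural monomers, so no arm is rebuilt.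

Key step: step 4

Assumption: capsaicin is bought as the pure E compound free of dihydrocapsaicin, and dihydrocapsaicin as the pure saturated amide. Ring A is the capsaicin-derived ring (unsaturated arm), ring B the dihydrocapsaicin-derived ring (saturated arm), and primed locants refer to ring B.

Step 1
Reactants: 1 dihydrocapsaicin
Product: 2 N-(3-bromo-4-hydroxy-5-methoxybenzyl)-8-methylnonanamide (5-bromodihydrocapsaicin)
Conditions: NBS (1.0 equiv), MeCN, −10 to 0 °C
Reagents that add atoms: N-bromosuccinimide, O=C1CCC(=O)N1Br
Why: Electrophilic aromatic bromination, in which the free phenol should steer bromine to C5, its only open ortho position (the para position carries the benzylic carbon), while the saturated arm offers no competing site.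

Step 2
Reactants: 2 N-(3-bromo-4-hydroxy-5-methoxybenzyl)-8-methylnonanamide
Product: 3 N-{3-bromo-4-[(di-tert-butylsilyl)oxy]-5-methoxybenzyl}-8-methylnonanamide (Si–H silyl ether of 2)
Conditions: t-Bu2SiHCl, imidazole, DMAP (cat.), DMF, rt to 40 °C
Reagents that add atoms: di-tert-butylchlorosilane, CC(C)(C)[SiH](Cl)C(C)(C)C
Why: O-silylation of the phenol by substitution at silicon, in which the acidic phenol reacts and the secondary amide does not, the hydrogen on silicon keeping the reagent small enough for the doubly ortho-substituted phenol and serving as the latent leaving group for the second Si–O bond.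

Step 3
Reactants: 3 N-{3-bromo-4-[(di-tert-butylsilyl)oxy]-5-methoxybenzyl}-8-methylnonanamide, 4 capsaicin
Product: 6 di-tert-butylsilylene-bridged bis(aryl ether) joining O4' of 5-bromodihydrocapsaicin to O4 of capsaicin, via bromosilane 5 (not isolated)
Conditions: NBS (1.0 equiv), CH2Cl2, 0 °C, dark; then 4, imidazole, DMAP (cat.), CH2Cl2/DMF, rt to 40 °C
Reagents that add atoms: none
Why: Bromination of the Si–H bond by NBS followed by nucleophilic substitution at silicon by the phenol of capsaicin, which is added only after the NBS is consumed so that its alkene and ring A never meet electrophilic bromine, while the two tert-butyl groups should slow exchange to symmetrical silanes.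

Step 4
Reactants: 6 di-tert-butylsilylene-bridged bis(aryl ether)
Product: 7 (E)-N-({6,6-di-tert-butyl-4,8-dimethoxy-10-[(8-methylnonanamido)methyl]dibenzo[d,f][1,3,2]dioxasilepin-2-yl}methyl)-8-methylnon-6-enamide (silicon-bridged biaryl)
Conditions: Pd(OAc)2 (5 mol %), PCy3·HBF4 (10 mol %), CsOPiv (2 equiv), p-xylene, 130 °C, argon
Reagents that add atoms: none
Why: Zerovalent palladium inserts into the C5'–Br bond of ring B, pivalate on the resulting divalent arylpalladium removes H5 of ring A in a concerted metalation–deprotonation to give an eight-membered diarylpalladacycle, and reductive elimination forms the C5–C5' bond. The closest known reaction type is the silicon-tethered palladium-catalysed intramolecular C–H arylation of di-tert-butyl bis(aryloxy)silanes, an established way to unsymmetrical o,o'-biphenols, applied here to two amide-bearing guaiacyl rings. The one ring closed is the seven-membered dibenzo[d,f][1,3,2]dioxasilepine, formed by aryl–aryl bond formation between the two carbons ortho to the bridging oxygens. No stereocentre is created: the biaryl axis carries only oxygen and hydrogen in its ortho positions and is not configurationally stable, and the E alkene of the ring A arm is a spectator. The step needs cross-selectivity, secured because each molecule holds exactly one C–Br bond and one reachable C–H bond, and site selectivity, secured because C3 of ring A carries OMe so that C5–H is the only hydrogen ortho to the bridging oxygen while C2–H and C6–H would demand larger rings. It also needs the arylpalladium to ignore the remote 1,2-disubstituted alkene and the Si–O bonds to last, which the entropic advantage of the tethered C–H cleavage, the bulky tert-butyl groups and the dry non-polar medium should provide.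

Step 5
Reactants: 7 silicon-bridged biaryl
Product: 8 6'',7''-dihydro-5',5'''-dicapsaicin
Conditions: TBAF (2.2 equiv), AcOH (2.2 equiv), THF, 0 °C to rt, degassed
Reagents that add atoms: none
Why: Fluoride-induced desilylation of both aryl silyl ether bonds, driven by the strength of the Si–F bond and buffered with acetic acid so that the electron-rich biphenol is released as the neutral phenol, with amides, methyl ethers and the E alkene untouched.

Compound list
1 | dihydrocapsaicin, N-(4-hydroxy-3-methoxybenzyl)-8-methylnonanamide | COc1cc(CNC(=O)CCCCCCC(C)C)ccc1O | starting material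
2 | N-(3-bromo-4-hydroxy-5-methoxybenzyl)-8-methylnonanamide (5-bromodihydrocapsaicin) | COc1cc(CNC(=O)CCCCCCC(C)C)cc(Br)c1O | intermediate
3 | N-{3-bromo-4-[(di-tert-butylsilyl)oxy]-5-methoxybenzyl}-8-methylnonanamide | COc1cc(CNC(=O)CCCCCCC(C)C)cc(Br)c1O[SiH](C(C)(C)C)C(C)(C)C | intermediate
4 | capsaicin, (E)-N-(4-hydroxy-3-methoxybenzyl)-8-methylnon-6-enamide | COc1cc(CNC(=O)CCCC/C=C/C(C)C)ccc1O | starting material
5 | N-{3-bromo-4-[(bromo-di-tert-butylsilyl)oxy]-5-methoxybenzyl}-8-methylnonanamide (bromosilane) | COc1cc(CNC(=O)CCCCCCC(C)C)cc(Br)c1O[Si](Br)(C(C)(C)C)C(C)(C)C | intermediate (not isolated)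
6 | di-tert-butylsilylene-bridged bis(aryl ether): one t-Bu2Si carrying the 2-bromo-6-methoxy-4-[(8-methylnonanamido)methyl]phenoxy group (ring B) and the 2-methoxy-4-{[(E)-8-methylnon-6-enamido]methyl}phenoxy group (ring A) | COc1cc(CNC(=O)CCCCCCC(C)C)cc(Br)c1O[Si](Oc1ccc(CNC(=O)CCCC/C=C/C(C)C)cc1OC)(C(C)(C)C)C(C)(C)C | intermediate
7 | (E)-N-({6,6-di-tert-butyl-4,8-dimethoxy-10-[(8-methylnonanamido)methyl]dibenzo[d,f][1,3,2]dioxasilepin-2-yl}methyl)-8-methylnon-6-enamide | COc1cc(CNC(=O)CCCC/C=C/C(C)C)cc2c1O[Si](C(C)(C)C)(C(C)(C)C)Oc1c(OC)cc(CNC(=O)CCCCCCC(C)C)cc1-2 | intermediate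
8 | 6'',7''-dihydro-5',5'''-dicapsaicin (E alkene) | COc1cc(CNC(=O)CCCC/C=C/C(C)C)cc(-c2cc(CNC(=O)CCCCCCC(C)C)cc(OC)c2O)c1O | target

Total step count: 5. Longest linear sequence: 5 steps (1 → 2 → 3 → 6 → 7 → 8); capsaicin 4 enters at step 3.

Steps most likely to fail

Step 4. The ring closure may suffer from protodebromination of ring B, from loss of the silicon bridge at 130 °C in the presence of carboxylate, or from migration of the alkene under palladium hydride. The same seven-membered ring would then be closed by a reductive coupling of two C–Br bonds at lower temperature. The fallback sets out from capsaicin 4 and bromosilane 5 and comes back at 7. Ortho-bromination of 4 (NBS, cat. i-Pr2NH, CH2Cl2, −40 °C, where the phenol ring should outpace the alkene) would give 5-bromocapsaicin F1. Substitution at the silicon of 5 by F1 (imidazole, DMAP) would give the di-tert-butyl bis(2-bromoaryloxy)silane F2. An intramolecular Ullmann-type homocoupling with zerovalent nickel (Ni(cod)2, 2,2'-bipyridine, DMF, 50 °C) should then deliver 7.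

Step 3. The second Si–O bond may not form cleanly, through slow substitution at the crowded silicon, ring bromination of 3 by NBS, or exchange to symmetrical silanes. The bridge would then be given up. The fallback sets out from 1 and 4 and comes back at 8. An equimolar mixture of both phenols would be oxidised with horseradish peroxidase and H2O2 (phosphate buffer/acetone, rt) in an untethered oxidative phenol coupling. This should give 8 beside the homodimers 5,5'-dicapsaicin F3 and 6'',7'',6''',7'''-tetrahydro-5',5'''-dicapsaicin F4. The three would be separated by their number of alkenes on silica gel impregnated with AgNO3.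

Step 2. Silylation of the doubly ortho-substituted phenol of 2 may stall, or the Si–H ether may not survive isolation. The bridge would then be built from the less hindered phenol with a doubly electrophilic silicon reagent. The fallback sets out from 4 and 2 and comes back at 6. Capsaicin 4 and t-Bu2Si(OTf)2 (2,6-lutidine, CH2Cl2, −78 °C) should give the aryloxy(di-tert-butyl)silyl triflate F5. This would be trapped in the same flask by 2 (2,6-lutidine, DMAP, −78 °C to rt) to give 6 without NBS and without 3 or 5.

Further compounds
F1 | step 4 | 5-bromocapsaicin, (E)-N-(3-bromo-4-hydroxy-5-methoxybenzyl)-8-methylnon-6-enamide | COc1cc(CNC(=O)CCCC/C=C/C(C)C)cc(Br)c1O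
F2 | step 4 | di-tert-butyl bis(2-bromoaryloxy)silane: t-Bu2Si carrying the 2-bromo-6-methoxy-4-[(8-methylnonanamido)methyl]phenoxy group and the 2-bromo-6-methoxy-4-{[(E)-8-methylnon-6-enamido]methyl}phenoxy group | COc1cc(CNC(=O)CCCCCCC(C)C)cc(Br)c1O[Si](Oc1c(Br)cc(CNC(=O)CCCC/C=C/C(C)C)cc1OC)(C(C)(C)C)C(C)(C)C
F3 | step 3 | 5,5'-dicapsaicin (both arms E-unsaturated) | COc1cc(CNC(=O)CCCC/C=C/C(C)C)cc(-c2cc(CNC(=O)CCCC/C=C/C(C)C)cc(OC)c2O)c1O
F4 | step 3 | 6'',7'',6''',7'''-tetrahydro-5',5'''-dicapsaicin (homodimer of dihydrocapsaicin) | COc1cc(CNC(=O)CCCCCCC(C)C)cc(-c2cc(CNC(=O)CCCCCCC(C)C)cc(OC)c2O)c1O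
F5 | step 2 | di-tert-butyl(2-methoxy-4-{[(E)-8-methylnon-6-enamido]methyl}phenoxy)silyl trifluoromethanesulfonate | COc1cc(CNC(=O)CCCC/C=C/C(C)C)ccc1O[Si](OS(=O)(=O)C(F)(F)F)(C(C)(C)C)C(C)(C)C
A1 | direct plan | N-[3-bromo-5-methoxy-4-(methoxymethoxy)benzyl]-8-methylnonanamide | COCOc1c(Br)cc(CNC(=O)CCCCCCC(C)C)cc1OC
A2 | direct plan | 3-methoxy-4-(methoxymethoxy)-5-(4,4,5,5-tetramethyl-1,3,2-dioxaborolan-2-yl)benzaldehyde | COCOc1c(OC)cc(C=O)cc1B1OC(C)(C)C(C)(C)O1
A3 | direct plan | N-{[5'-formyl-3,3'-dimethoxy-2,2'-bis(methoxymethoxy)biphenyl-5-yl]methyl}-8-methylnonanamide | COCOc1c(OC)cc(C=O)cc1-c1cc(CNC(=O)CCCCCCC(C)C)cc(OC)c1OCOC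
A4 | direct plan | N-{[3,3'-dimethoxy-2,2'-bis(methoxymethoxy)-5'-[(pent-4-enamido)methyl]biphenyl-5-yl]methyl}-8-methylnonanamide | C=CCCC(=O)NCc1cc(OC)c(OCOC)c(-c2cc(CNC(=O)CCCCCCC(C)C)cc(OC)c2OCOC)c1
A5 | direct plan | (E)-1-bromo-3-methylbut-1-ene | CC(C)/C=C/Br
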